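The over-reaction product levels off in the earlier runs, and I read a clock from them before I reckon the four new flasks.

| flask | substrate | partner | remark | time |
|---|---|---|---|---|
| winter | 0.088 M | 0.176 M | run made earlier |  |
| summer | 0.088 M | 0.088 M | run made earlier |  |
| dawn | 0.088 M | 0.13 M | run made earlier |  |
| noon | 0.13 M | 0.176 M | run made earlier |  |
| ash | 0.088 M | 0.176 M (fed, over 80 min) | all else is in the flask from the start; the feed brings no volume worth counting | 2.0 h |
| alder | 0.088 M (in portions, 2, over 80 min) | 0.176 M | first portion at the start, last at 80 min | 2.0 h |
| oak | 0.088 M | 0.176 M | everything together at the start | 2.0 h |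
| elm | 0.088 M (fed, over 80 min) | 0.176 M | all else is in the flask from the start; the feed brings no volume worth counting | 2.0 h |

| run | time / min | over-reaction product / % | target / % |
|---|---|---|---|
| winter | 30.0 | 34 | 11 |
| winter | 60.0 | 46 | 3 |
| winter | 90.0 | 48 | 0 |
| winter | 120 | 45 | 0 |
| summer | 20.0 | 12 | 8 |
| summer | 40.0 | 24 | 3 |
| summer | 50.0 | 26 | 4 |
| summer | 80.0 | 29 | 0 |
| dawn | 6.00 | 0 | 7 |
| dawn | 12.0 | 7 | 15 |
| dawn | 30.0 | 27 | 11 |
| dawn | 80.0 | 38 | 1 |
| noon | 20.0 | 23 | 16 |
| noon | 40.0 | 36 | 6 |
| noon | 50.0 | 42 | 2 |
| noon | 80.0 | 43 | 0 |

(scatter of a reading: 1.5 percentage points)



1. the flask with the highest amount of over-reaction product, in percent of the substrate charged ("all alike" if they lie within 1.5 percentage points) (ash / alder / oak / elm / all alike)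
2. final over-reaction product, as a percentage of the substrate charged, in ash
3. final over-reaction product, as a percentage of the substrate charged, in alder
4. final over-reaction product, as a percentage of the substrate charged, in oak
5. final over-reaction product, as a percentage of the substrate charged, in elm

I add target and over-reaction product into a coupled share, the part of the substrate that has met partner. In the dawn run it reads 7.00% at 6.00 min and 22.0% at 12.0 min, so its second stretch is steeper than its first. That is the lag of two time constants in series: something waits between substrate and coupling.

Then comes a knee. The summer run reads 20.0% at 20.0 min against a level of 29.0% at 80.0 min, and an exponential approach through those points has the time constant 17.1 min. I call this reading the partner clock: the time in which partner's power to couple fades by a factor e. The noon run goes flat at a coupled share that, at one partner per substrate, is a third of its partner charge. So in the noon run coupling accounts for that part of the partner charge, and I commit to the rest being lost by itself, though these runs do not prove it.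

Oak has the winter charges, so I take the winter level, 46.5%. In alder I let the first portion carry half of that, 23.2%. I take the last portion as a small correction, since by my clock partner has faded to 0.928% of its charge by then. In elm I reckon the feed that meets live partner as clock over feed time, 21.4% of the charge, and at the winter share of that it gives 9.94%; I expect the over-reaction product of elm between 9.94% and 21.4%. In ash I reckon fed partner to stand near feed rate times clock, 0.0376 M, lower than the charge, and I put no number on the over-reaction product of ash.

The forecast names oak and gives 16% in ash, 47% in alder, 47% in oak and 46% in elm, holding that “Feeding substrate therefore changes little, and portions likewise”, and my alder and elm lie below it. The flasks give 37.7% in ash, 26.1% in alder, 47.1% in oak and 12.7% in elm, which puts oak ahead.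

    substrate → intermediate (k = 0.00280 s⁻¹)
    partner + intermediate → target (k = 0.00910 L mol⁻¹ s⁻¹)
    partner → decomposed reagent (k = 9.80 × 10⁻⁴ s⁻¹)
    target → over-reaction product (k = 0.00150 s⁻¹)
    intermediate → side product (k = 2.90 × 10⁻⁴ s⁻¹)

In elm the partner's decay ran while substrate was still coming in: 99% of its turnover up to 2.0 h lay behind it after 1.00 h. By the end of the feed in elm partner stood at 0.360% of its charge and intermediate at 46.5% of the substrate charge, and the over-reaction product of elm ends at 12.7%, inside my range. Alder runs on the same clock: its last portion came after 4.68 clocks and met 0.543% of the partner charge, where the clock gives 0.928%. The over-reaction product of alder stands at 25.7% at 1.33 h, just before that portion, and at 26.1% at 20.0 h.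

The data are calculated on assumed constants, and the scatter is random.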